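## Analysis of the target

The target is a 1,2-dioxane, numbered here O1, O2, C3, C4, C5, C6: C3 is a mixed ketal carbon (ring oxygen O2, a methoxy group, a sixteen-carbon chain) and C6 is a secondary peroxide carbon carrying the acetic acid arm C7–C8. Systematic names of the intermediates number the ring from the other end, so the acetate-bearing carbon becomes position 3 and the ketal carbon position 6. The chain runs from C3 through three CH2 groups to a conjugated (E)-enyne and then through seven CH2 groups to a methyl ketone. The two stereocenters, C3 (R) and C6 (S), are 1,4-related: methoxy and acid arm are cis, so the chair has the methoxy group axial and both carbon substituents equatorial. That is the arrangement the anomeric effect favours, so C3 can be set by equilibration and only C6 needs absolute control. The sensitive groups are the O–O bond (low-valent metals, phosphines, hydrides, hydrogenation catalysts), the C6–H bond (base-induced Kornblum–DeLaMare cleavage), the β-peroxy carboxyl unit (β-elimination), the acid-labile peroxyketal, the enyne and the methyl ketone. The difficulty is to build a ring peroxide with a defined secondary C–O centre and a mixed methoxy/peroxy ketal while carrying or attaching an unsaturated keto chain and a carboxylic acid. The plan rests on the fact that C4 and C5 are the only ring atoms not bonded to oxygen: a temporary C4=C5 double bond makes the ring closure a C–C bond formation far from the peroxide, and lets the O2–C3 bond be made first, between two separate halves, as an open-chain peroxyketal.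

## Retrosynthetic reasoning

**21 ⇒ 20.** The last operation is a functional-group change: acid 21 is freed from methyl ester 20. The carboxyl group travels as an ester because a free acid β to the peroxide would interfere with the acid- and base-mediated steps. It is a methyl ester because the ketal equilibration is run in the alcohol matching the methoxy group, where a methyl ester cannot be scrambled. The forward step must cleave the ester without β-elimination of the peroxide.

**20 ⇒ 15 + 19.** The bond between the alkyne carbon and the alkene carbon of the enyne is cut. It can be formed under conditions a saturated dialkyl peroxide tolerates, with the alkene geometry fixed beforehand. The cut gives two halves of similar size and keeps enyne and ketone away from metathesis and reduction. Forward, a Sonogashira coupling joins terminal alkyne 15 and (E)-iodoalkene 19.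

**19 ⇒ 18 ⇒ 16.** The iodine-bearing carbon is removed to give aldehyde 18, which goes back to terminal alkene 16 by exchanging C=O for C=CH2. Forward, oxidative cleavage and a one-carbon (E)-selective iodo-olefination must distinguish the aldehyde from the methyl ketone, which the Takai reaction does.

**15 ⇒ 14 ⇒ 13 ⇒ 12.** Three changes without skeletal disconnection: the alkyne C–H becomes a triisopropylsilyl cap (14), C3 is allowed to be an epimer mixture (13), and a C4=C5 double bond is introduced (12). The cap is needed because a free alkyne would enter enyne metathesis and be reduced with the ring alkene. Forward, the ring alkene must be saturated without touching O–O or the capped alkyne, and C3 is then set thermodynamically.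

**12 ⇒ 11.** The C4=C5 bond is cut (ring-closing metathesis in the forward sense), giving the acyclic peroxyketal 11 with a vinyl group on C3 and an ester-terminated alkenyl group on C6. Cutting the ring at a C–O bond instead would mean an intramolecular substitution at a hindered ketal or at the stereogenic secondary carbon. What is gained is an open-chain precursor that divides at the O2–C3 bond. Forward, the catalyst must close the six-membered ring faster than it oligomerizes the diene, and must leave the peroxide alone.

**11 ⇒ 3 + 10.** The O2–C3 bond is cut into hydroperoxide 3 and dimethyl ketal 10. The C6–O1 bond is not chosen because making it would be a substitution at a stereogenic, allylic, base-sensitive carbon. Exchange at the ketal carbon runs through a stabilized cation under weak acid and never touches C6. Forward, one methoxy group must be exchanged, and attack must occur at the ketal carbon and not at the vinyl terminus.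

**3 ⇒ 2 ⇒ 1.** The C6–O1 bond and the whole O–O unit come from ene photooxygenation of the symmetric diester 1. Its symmetry allows only one constitutional isomer, and the alkene shifted by the ene reaction is the alkenyl group needed for metathesis. The racemate 2 is separated into enantiomers to give 3, the only source of absolute configuration.

**10 ⇒ 9 ⇒ 8 ⇒ 6 ⇒ 4.** The ketal goes back to vinyl ketone 9. The acyl–vinyl bond is cut to give Weinreb amide 8, made from silylated acid 6 and from hex-5-ynoic acid 4. The carboxyl carbon of 4 thus becomes C3, and its three CH2 groups and alkyne are the inner part of the side chain.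

## Alternatives that were turned down

**Alternative 1:** The C3–O2 bond is cut and C3 is joined to C8 as a ring alkene, giving the cyclohexenyl hydroperoxide {5-[(4S)-4-hydroperoxycyclohex-1-en-1-yl]pent-1-yn-1-yl}trimethylsilane A2, whose carbocycle holds C3–C8. Forward, ozone cleaves the alkene; the ketone oxide at C3 is trapped by the C6 hydroperoxide and C8 is released as an aldehyde, giving 2-[(3S)-6-hydroperoxy-6-[5-(trimethylsilyl)pent-4-yn-1-yl]-1,2-dioxan-3-yl]acetaldehyde A1.
- For it: one metal-free step makes the ring, oxidizes C3 and unmasks the acid arm. On step economy and absence of a transition metal near the peroxide it is stronger than the chosen route.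
- Against it:
  - The primary ozonide must fragment towards the ketone oxide at C3; the other direction puts the carbonyl oxide on C8.
  - The ketone oxide is tethered to the new aldehyde, so ordinary recombination to a bicyclic ozonide competes with capture by the hydroperoxide.
  - A1 is a geminal hydroperoxy peroxide with a free aldehyde; it still needs OOH-to-OMe exchange and oxidation to the acid, both beside a hydroperoxide.
  - A2 must be made as a single enantiomer, by substitution at a secondary carbon or by resolution, so the C6 problem is no easier.
- In its place the chosen route offers a ring closure without a competing intramolecular path, the correct methoxy ketal from the start and the acid arm at its final oxidation level.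

**Alternative 2:** Both C–O bonds of the peroxide are cut, leading to the oxetane ketal (R)-2-[3,3-dimethoxy-8-(trimethylsilyl)oct-7-yn-1-yl]oxetane A4. Forward, anhydrous H2O2 with Me3SiOTf turns the dimethyl ketal into a hydroperoxy ketal, whose terminal oxygen opens the activated oxetane at C6 with inversion, giving 2-[(3S,6R)-6-methoxy-6-[5-(trimethylsilyl)pent-4-yn-1-yl]-1,2-dioxan-3-yl]ethan-1-ol A3.
- For it: C6 is set stereospecifically from an enantiopure oxetane with no resolution and no loss of half the material. On that point it is stronger than the chosen route. The methoxy ketal arrives in the same step.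
- Against it:
  - Hydroperoxide opening of oxetanes is reliable at cation-stabilizing carbons; C6 is an unactivated secondary carbon, so the needed Lewis acid strength also ionizes the ketal.
  - External H2O2 can attack the primary oxetane carbon, and the ketal can exchange twice to a geminal dihydroperoxide.
  - Anhydrous H2O2 with a silyl triflate is hazardous.
  - A4 takes several steps, and A3 must be oxidized to the acid in two late steps beside the peroxide.
- In its place the chosen route makes each bond in a separate mild operation and carries the acid arm at its final oxidation level.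

**Alternative 3:** The C3–O2 and C3–OMe bonds are cut and C3 becomes an alkyne carbon, leading to tert-butyl{[(3S)-3-hydroperoxy-11-(triisopropylsilyl)undeca-6,10-diyn-1-yl]oxy}diphenylsilane A6. Forward, Hg(OTf)2 (divalent mercury) in methanol activates the internal alkyne, the hydroperoxide adds 6-exo-dig, and methanol adds to the resulting peroxycarbenium ion, giving tert-butyl{2-[(3S,6R)-6-methoxy-6-[5-(triisopropylsilyl)pent-4-yn-1-yl]-1,2-dioxan-3-yl]ethoxy}diphenylsilane A5.
- For it: the carbon skeleton comes convergently from a diyne, and ring, ketal and methoxy group form in one step. On convergence it is stronger.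
- Against it:
  - The first adduct is a vinyl peroxide, a class prone to O–O cleavage and rearrangement.
  - A free hydroperoxide meets a strongly oxophilic, redox-active metal salt.
  - Addition at the wrong alkyne carbon (7-endo) and plain ketone formation compete.
  - A6 is again an enantiopure secondary hydroperoxide, now on a long chain, so resolution or substitution comes late and on valuable material.
  - Desilylation and a two-step oxidation follow.
- In its place the chosen route resolves a small early hydroperoxide, avoids enol peroxides and uses a ring closure of a known type.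

Key step: step 8

Remark on the chemistry (assumption): the elution order of the enantiomers of 2 cannot be predicted, so 3 is taken to be identified by correlation (reduction of a sample to the allylic alcohol, Mosher ester analysis) before it is carried on.

## Route

Step 1
Reactants: 1 dimethyl (E)-hex-3-enedioate
Product: 2 dimethyl (E)-4-hydroperoxyhex-2-enedioate (racemate)
Conditions: O2, 5,10,15,20-tetraphenylporphyrin (cat.), hν (white LED), CCl4, 10 °C
Reagents that add atoms: dioxygen, O=O
Why: Schenck ene reaction of singlet oxygen: oxygen adds to one alkene carbon, an allylic hydrogen α to the ester is transferred and the double bond moves into conjugation; 1 is symmetric, so only one constitutional isomer can form. The alkene is (E)-disubstituted and electron-poor, so the reaction is slow and a solvent with a long singlet-oxygen lifetime is used; the stereocenter forms without control, and the geometry of the new enoate is irrelevant because that alkene is cut out in step 8.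

Step 2
Reactants: 2 dimethyl (E)-4-hydroperoxyhex-2-enedioate (racemate)
Product: 3 dimethyl (R,E)-4-hydroperoxyhex-2-enedioate
Conditions: preparative HPLC on amylose tris(3,5-dimethylphenylcarbamate)/silica, hexane–i-PrOH, 20 °C
Reagents that add atoms: none
Why: Direct chromatographic separation of enantiomers on a polysaccharide carbamate phase, a standard operation for secondary hydroperoxides, fixes the configuration of the future C6. It is preferred to a kinetic resolution because the two carbon groups at the carbinol carbon (CH2CO2Me and CH=CHCO2Me) are of similar size, so neither the selectivity nor the sense of an enzyme- or reagent-based discrimination could be relied on.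

Step 3
Reactants: 4 hex-5-ynoic acid
Product: 6 6-(triisopropylsilyl)hex-5-ynoic acid, via lithium 6-lithiohex-5-ynoate 5 (not isolated)
Conditions: n-BuLi (2.2 equiv), THF, −78 °C; i-Pr3SiCl (1.1 equiv), −78 °C to rt; aq. HCl
Reagents that add atoms: chlorotriisopropylsilane, CC(C)[Si](Cl)(C(C)C)C(C)C
Why: Double deprotonation (acid, then alkyne C–H) and C-silylation of the acetylide; the lithium carboxylate is a poor nucleophile for the hindered silyl chloride and does not add n-BuLi at −78 °C. The bulky cap later keeps the alkyne out of enyne metathesis and diimide reduction.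

Step 4
Reactants: 6 6-(triisopropylsilyl)hex-5-ynoic acid
Product: 8 N-methoxy-N-methyl-6-(triisopropylsilyl)hex-5-ynamide, via acyl imidazolide 7 (not isolated)
Conditions: 1,1'-carbonyldiimidazole, CH2Cl2, rt; MeNH(OMe)·HCl, rt
Reagents that add atoms: N,O-dimethylhydroxylamine hydrochloride, CNOC.Cl
Why: Amide formation through the acyl imidazolide gives the Weinreb amide needed for clean mono-addition of a carbon nucleophile.

Step 5
Reactants: 8 N-methoxy-N-methyl-6-(triisopropylsilyl)hex-5-ynamide
Product: 9 8-(triisopropylsilyl)oct-1-en-7-yn-3-one
Conditions: CH2=CHMgBr (1.5 equiv), THF, −20 to 0 °C; poured into cold 1 M HCl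
Reagents that add atoms: vinylmagnesium bromide, C=C[Mg]Br
Why: Weinreb ketone synthesis: the magnesium chelate of the tetrahedral adduct survives until work-up, so a second addition is excluded. The inverse quench into cold acid keeps the liberated N,O-dimethylhydroxylamine protonated so that it cannot add to the vinyl ketone.

Step 6
Reactants: 9 8-(triisopropylsilyl)oct-1-en-7-yn-3-one
Product: 10 3,3-dimethoxy-8-(triisopropylsilyl)oct-1-en-7-yne
Conditions: MeOSiMe3 (3 equiv), Me3SiOTf (5 mol %), CH2Cl2, −78 °C; pyridine quench
Reagents that add atoms: methoxytrimethylsilane, CO[Si](C)(C)C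
Why: Noyori ketalization under aprotic conditions: the silyl triflate activates the carbonyl group and the silyl ether delivers the methoxy groups, so the enone is ketalized without the conjugate addition of alcohol that protic acid in methanol would cause. The intermediate methoxyallyl cation is attacked at the oxygen-bearing carbon, as oxygen nucleophiles do in Ferrier-type reactions.

Step 7
Reactants: 3 dimethyl (R,E)-4-hydroperoxyhex-2-enedioate; 10 3,3-dimethoxy-8-(triisopropylsilyl)oct-1-en-7-yne
Product: 11 dimethyl (R,E)-4-{[3-methoxy-8-(triisopropylsilyl)oct-1-en-7-yn-3-yl]peroxy}hex-2-enedioate (both epimers at the ketal carbon)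
Conditions: 10 (2 equiv), PPTS (10 mol %), 5 Å molecular sieves, CH2Cl2, 0 °C to rt
Reagents that add atoms: none
Why: Acid-catalysed transketalization to a mixed peroxyketal: PPTS ionizes the dimethyl ketal to a methoxy-stabilized allyl cation, which the hydroperoxide oxygen captures at the oxygen-bearing carbon while the sieves take up the methanol released. The C–O bond at the stereocenter of 3 is not broken, so its R configuration is retained; the new ketal carbon forms as both epimers, which step 10 corrects.

Step 8
Reactants: 11 dimethyl (R,E)-4-{[3-methoxy-8-(triisopropylsilyl)oct-1-en-7-yn-3-yl]peroxy}hex-2-enedioate (both epimers at the ketal carbon)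
Product: 12 methyl 2-[(3R)-6-methoxy-6-[5-(triisopropylsilyl)pent-4-yn-1-yl]-3,6-dihydro-1,2-dioxin-3-yl]acetate (both epimers at C6)
Conditions: second-generation Hoveyda–Grubbs catalyst RuCl2(H2IMes)(=CH-C6H4-2-O-i-Pr) (2 × 5 mol %), CH2Cl2 (3 mM), 40 °C, Ar sparge
Reagents that add atoms: none
Why: Ring-closing olefin metathesis by the Chauvin mechanism: the ruthenium carbene exchanges onto the monosubstituted vinyl group at the ketal carbon, the new alkylidene adds intramolecularly to the enoate alkene to give a ruthenacyclobutane, and cycloreversion releases the ring alkene and an ester-substituted carbene that the next substrate molecule turns over, so the net by-product is methyl acrylate. The closest known reaction type is ring-closing metathesis of dienes that contain a dialkyl peroxide link, together with metathesis of vinyl ketals; an allylic peroxyketal paired with an acrylate-type alkene has not been tried. The one ring formed, the six-membered 3,6-dihydro-1,2-dioxine, is closed by making the C4=C5 double bond between the alkene carbons attached to the ketal carbon and to the peroxide-bearing CH, and in a ring of this size only the cis alkene can form. No stereocenter is created: the CH centre keeps the R configuration of 3 because none of its bonds takes part, and the ketal carbon stays a mixture. The step needs cyclization to win over oligomerization and over ruthenium-induced O–O cleavage; high dilution and the favourable ring size serve the first, and the absence of O–H groups and of ring strain in the peroxide serves the second. The silyl cap keeps the alkyne out of enyne metathesis, and the crowded, doubly oxygenated allylic position of the vinyl group slows its homodimerization and its capping by released acrylate.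

Step 9
Reactants: 12 methyl 2-[(3R)-6-methoxy-6-[5-(triisopropylsilyl)pent-4-yn-1-yl]-3,6-dihydro-1,2-dioxin-3-yl]acetate (both epimers at C6)
Product: 13 methyl 2-[(3S)-6-methoxy-6-[5-(triisopropylsilyl)pent-4-yn-1-yl]-1,2-dioxan-3-yl]acetate (both epimers at C6)
Conditions: KO2CN=NCO2K (excess, in portions), AcOH, CH2Cl2–MeOH, 0 °C to rt
Reagents that add atoms: none
Why: Diimide made in the flask transfers two hydrogens to the cis ring alkene and does not reduce O–O bonds, a known way to saturate unsaturated cyclic peroxides, including ones whose alkene is flanked by fully substituted carbons; the bulky silyl group shields the alkyne. Acidic generation is chosen because the allylic peroxide C–H of 12 is prone to base-induced Kornblum–DeLaMare cleavage. The descriptor of the ring CH carbon changes from R to S only because the CIP priorities change on saturation.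

Step 10
Reactants: 13 methyl 2-[(3S)-6-methoxy-6-[5-(triisopropylsilyl)pent-4-yn-1-yl]-1,2-dioxan-3-yl]acetate (both epimers at C6)
Product: 14 methyl 2-[(3S,6R)-6-methoxy-6-[5-(triisopropylsilyl)pent-4-yn-1-yl]-1,2-dioxan-3-yl]acetate
Conditions: TsOH·H2O (10 mol %), MeOH, rt; NaHCO3; chromatography, minor epimer resubjected
Reagents that add atoms: methanol, CO
Why: Acid ionizes the methoxy peroxyketal reversibly to a cyclic peroxycarbenium ion (or to the ring-opened oxocarbenium ion, which recloses), and methanol adds back under thermodynamic control. The favoured chair has the methoxy group axial (anomeric effect with the ring oxygen) and both carbon substituents equatorial, which is the 3S,6R isomer with methoxy cis to the ester arm. The ring CH stereocenter is not involved, and the methyl ester is inert in methanol.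

Step 11
Reactants: 14 methyl 2-[(3S,6R)-6-methoxy-6-[5-(triisopropylsilyl)pent-4-yn-1-yl]-1,2-dioxan-3-yl]acetate
Product: 15 methyl 2-[(3S,6R)-6-methoxy-6-(pent-4-yn-1-yl)-1,2-dioxan-3-yl]acetate
Conditions: Bu4NF (1.5 equiv), AcOH (1.5 equiv), THF, 0 °C to rt
Reagents that add atoms: none
Why: Fluoride cleaves the C(sp)–Si bond and the acetylide is protonated at once. Acetic acid buffers the basicity of Bu4NF so that the peroxide C–H and the β-peroxy ester are not exposed to strong base.

Step 12
Reactants: 16 undec-10-en-2-one
Product: 18 9-oxodecanal, via ozonide 17 (not isolated)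
Conditions: O3, CH2Cl2, −78 °C; PPh3, −78 °C to rt
Reagents that add atoms: ozone, [O-][O+]=O
Why: Ozonolysis (Criegee mechanism) of the terminal alkene gives the ozonide, which PPh3 reduces to the aldehyde; the ketone is inert.

Step 13
Reactants: 18 9-oxodecanal
Product: 19 (E)-11-iodoundec-10-en-2-one
Conditions: CrCl2 (6 equiv), CHI3 (2 equiv), THF–1,4-dioxane (1:6), 0 °C to rt
Reagents that add atoms: iodoform, IC(I)I
Why: Takai olefination: CrCl2 reduces iodoform to a geminal dichromium species that adds to the aldehyde, and elimination from the adduct gives the (E)-iodoalkene, with the dioxane cosolvent raising the E preference. The reagent reacts far faster with aldehydes than with ketones, so the methyl ketone needs no protection.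

Step 14
Reactants: 15 methyl 2-[(3S,6R)-6-methoxy-6-(pent-4-yn-1-yl)-1,2-dioxan-3-yl]acetate; 19 (E)-11-iodoundec-10-en-2-one
Product: 20 methyl 2-[(3S,6R)-6-methoxy-6-[(6E)-15-oxohexadec-6-en-4-yn-1-yl]-1,2-dioxan-3-yl]acetate
Conditions: PdCl2(PPh3)2 (5 mol %), CuI (10 mol %), Et3N, THF, rt, degassed
Reagents that add atoms: none
Why: Sonogashira coupling: oxidative addition of the iodoalkene to zerovalent palladium with retention, transmetalation from the copper acetylide and reductive elimination, so the E geometry of 19 is carried into the enyne. Saturated, unstrained dialkyl peroxides tolerate palladium/copper coupling and a tertiary amine at room temperature; ketone and ester are spectators.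

Step 15
Reactants: 20 methyl 2-[(3S,6R)-6-methoxy-6-[(6E)-15-oxohexadec-6-en-4-yn-1-yl]-1,2-dioxan-3-yl]acetate
Product: 21 2-[(3S,6R)-6-methoxy-6-[(6E)-15-oxohexadec-6-en-4-yn-1-yl]-1,2-dioxan-3-yl]acetic acid
Conditions: LiOH (2.5 equiv), THF–H2O (3:1), 0 °C; cold dilute HCl to pH 4
Reagents that add atoms: lithium hydroxide, [Li+].[OH-]
Why: Saponification of the methyl ester at 0 °C, the usual way to free the acid of β-peroxy acetates of cyclic peroxides; ester hydrolysis should be faster than β-elimination of the peroxide or attack at the hindered ketal. Acidifying only to pH 4 in the cold spares the peroxyketal; no stereocenter is touched.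

## Compound list

1 | dimethyl (E)-hex-3-enedioate | COC(=O)C/C=C/CC(=O)OC | starting material
2 | dimethyl (E)-4-hydroperoxyhex-2-enedioate (racemate) | COC(=O)CC(OO)/C=C/C(=O)OC | intermediate
3 | dimethyl (R,E)-4-hydroperoxyhex-2-enedioate | OO[C@@H](/C=C/C(=O)OC)CC(=O)OC | intermediate
4 | hex-5-ynoic acid | OC(=O)CCCC#C | starting material
5 | lithium 6-lithiohex-5-ynoate (not isolated) | [Li]C#CCCCC(=O)O[Li] | intermediate
6 | 6-(triisopropylsilyl)hex-5-ynoic acid | OC(=O)CCCC#C[Si](C(C)C)(C(C)C)C(C)C | intermediate
7 | 1-(1H-imidazol-1-yl)-6-(triisopropylsilyl)hex-5-yn-1-one (acyl imidazolide, not isolated) | O=C(CCCC#C[Si](C(C)C)(C(C)C)C(C)C)n1ccnc1 | intermediate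
8 | N-methoxy-N-methyl-6-(triisopropylsilyl)hex-5-ynamide | CON(C)C(=O)CCCC#C[Si](C(C)C)(C(C)C)C(C)C | intermediate
9 | 8-(triisopropylsilyl)oct-1-en-7-yn-3-one | C=CC(=O)CCCC#C[Si](C(C)C)(C(C)C)C(C)C | intermediate
10 | 3,3-dimethoxy-8-(triisopropylsilyl)oct-1-en-7-yne | C=CC(OC)(OC)CCCC#C[Si](C(C)C)(C(C)C)C(C)C | intermediate
11 | dimethyl (R,E)-4-{[3-methoxy-8-(triisopropylsilyl)oct-1-en-7-yn-3-yl]peroxy}hex-2-enedioate, both epimers at the ketal carbon | C=CC(OC)(CCCC#C[Si](C(C)C)(C(C)C)C(C)C)OO[C@@H](/C=C/C(=O)OC)CC(=O)OC | intermediate
12 | methyl 2-[(3R)-6-methoxy-6-[5-(triisopropylsilyl)pent-4-yn-1-yl]-3,6-dihydro-1,2-dioxin-3-yl]acetate, both epimers at C6 | COC1(CCCC#C[Si](C(C)C)(C(C)C)C(C)C)C=C[C@@H](CC(=O)OC)OO1 | intermediate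
13 | methyl 2-[(3S)-6-methoxy-6-[5-(triisopropylsilyl)pent-4-yn-1-yl]-1,2-dioxan-3-yl]acetate, both epimers at C6 | COC1(CCCC#C[Si](C(C)C)(C(C)C)C(C)C)CC[C@@H](CC(=O)OC)OO1 | intermediate
14 | methyl 2-[(3S,6R)-6-methoxy-6-[5-(triisopropylsilyl)pent-4-yn-1-yl]-1,2-dioxan-3-yl]acetate | CO[C@@]1(CCCC#C[Si](C(C)C)(C(C)C)C(C)C)CC[C@@H](CC(=O)OC)OO1 | intermediate
15 | methyl 2-[(3S,6R)-6-methoxy-6-(pent-4-yn-1-yl)-1,2-dioxan-3-yl]acetate | CO[C@@]1(CCCC#C)CC[C@@H](CC(=O)OC)OO1 | intermediate
16 | undec-10-en-2-one | CC(=O)CCCCCCCC=C | starting material
17 | 9-(1,2,4-trioxolan-3-yl)nonan-2-one (ozonide, not isolated) | CC(=O)CCCCCCCC1OCOO1 | intermediate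
18 | 9-oxodecanal | CC(=O)CCCCCCCC=O | intermediate
19 | (E)-11-iodoundec-10-en-2-one | CC(=O)CCCCCCC/C=C/I | intermediate
20 | methyl 2-[(3S,6R)-6-methoxy-6-[(6E)-15-oxohexadec-6-en-4-yn-1-yl]-1,2-dioxan-3-yl]acetate | CO[C@@]1(CCCC#C/C=C/CCCCCCCC(C)=O)CC[C@@H](CC(=O)OC)OO1 | intermediate
21 | 2-[(3S,6R)-6-methoxy-6-[(6E)-15-oxohexadec-6-en-4-yn-1-yl]-1,2-dioxan-3-yl]acetic acid | CO[C@@]1(CCCC#C/C=C/CCCCCCCC(C)=O)CC[C@@H](CC(=O)O)OO1 | target

## Step count and least certain steps

Total: 15 steps. Longest linear sequence: 11 steps, from hex-5-ynoic acid 4 (steps 3–11, 14, 15). The hydroperoxide branch (steps 1, 2) and the iodoalkene branch (steps 12, 13) are shorter.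

**Step 8 (key step).** What may go wrong:
- Slow initiation and turnover, because one alkene is shielded by a fully substituted carbon and the other is electron-poor.
- Oligomerization, or capping of the vinyl group by the released acrylate.
- Ruthenium-promoted O–O cleavage or rearrangement of the allylic peroxide once the ring has formed.

Fallback: the ring is closed at the O1–C6 bond instead, by intramolecular conjugate addition of a hydroperoxy ketal to an enoate, known chemistry for this ring type. It sets out from Weinreb amide 8 and comes back at 14.
- CH2=CHCH2CH2MgBr adds to 8 to give the ketone 10-(triisopropylsilyl)dec-1-en-9-yn-5-one F1.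
- Wittig methylenation (Ph3PCH3Br, KOt-Bu) gives the diene 5-methylidene-10-(triisopropylsilyl)dec-1-en-9-yne F2.
- Cross-metathesis with methyl acrylate at the monosubstituted alkene, using the catalyst of step 8, gives methyl (E)-6-methylidene-11-(triisopropylsilyl)undec-2-en-10-ynoate F3.
- Ozonolysis of the electron-rich methylidene group in CH2Cl2–MeOH at −78 °C gives the methoxy hydroperoxide methyl (E)-6-hydroperoxy-6-methoxy-11-(triisopropylsilyl)undec-2-en-10-ynoate F4.
- Et2NH in CF3CH2OH closes the ring to methyl 2-[6-methoxy-6-[5-(triisopropylsilyl)pent-4-yn-1-yl]-1,2-dioxan-3-yl]acetate as all four stereoisomers F5.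
- Acidic methanol as in step 10 gives the racemic (3S*,6R*) ester F6, from which 14 is separated on a chiral stationary phase.

This fallback gives up the early resolution: C6 forms without control, and hydroperoxide 3 and ketal 10 are no longer needed.

**Step 7.** What may go wrong:
- Attack of the hydroperoxide at the terminal carbon of the methoxyallyl cation.
- Loss of methanol from 10 to a methoxydiene.
- Exchange of both methoxy groups, or an unfavourable equilibrium position.

Fallback, from 10 back to 11: Me3SiOTf and i-Pr2NEt convert 10 into the enol ether 3-methoxy-8-(triisopropylsilyl)octa-1,3-dien-7-yne F7. Hydroperoxide 3 is then added across the enol ether with catalytic PPTS. This addition releases no methanol and cannot exchange a second time.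

**Step 1.** What may go wrong: a very slow ene reaction of the electron-poor (E)-alkene, so that sensitizer bleaching, radical-chain autoxidation and decomposition of the product take over during long irradiation. Fallback, from 1 back to 2: Wohl–Ziegler bromination (N-bromosuccinimide, radical initiator, PhCF3, 80 °C) gives dimethyl (E)-4-bromohex-2-enedioate F8. Silver-assisted perhydrolysis (AgOCOCF3, anhydrous H2O2 in Et2O, 0 °C) replaces bromide by the hydroperoxy group.

**Step 6.** What may go wrong: conjugate addition of the methoxy donor, polymerization of the vinyl ketone, or isomerization of the product to an enol ether under the Lewis acid. Fallback, from 9 back to 10, with the alkene masked during ketalization: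
- HBr in CH2Cl2 at 0 °C adds to the enone to give 1-bromo-8-(triisopropylsilyl)oct-7-yn-3-one F9.
- HC(OMe)3, MeOH and catalytic TsOH give 1-bromo-3,3-dimethoxy-8-(triisopropylsilyl)oct-7-yne F10.
- KOt-Bu in THF eliminates HBr to give 10.

## Further compounds

F1 | step 8 | 10-(triisopropylsilyl)dec-1-en-9-yn-5-one | C=CCCC(=O)CCCC#C[Si](C(C)C)(C(C)C)C(C)C
F2 | step 8 | 5-methylidene-10-(triisopropylsilyl)dec-1-en-9-yne | C=CCCC(=C)CCCC#C[Si](C(C)C)(C(C)C)C(C)C
F3 | step 8 | methyl (E)-6-methylidene-11-(triisopropylsilyl)undec-2-en-10-ynoate | COC(=O)/C=C/CCC(=C)CCCC#C[Si](C(C)C)(C(C)C)C(C)C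
F4 | step 8 | methyl (E)-6-hydroperoxy-6-methoxy-11-(triisopropylsilyl)undec-2-en-10-ynoate (racemate) | COC(=O)/C=C/CCC(OC)(OO)CCCC#C[Si](C(C)C)(C(C)C)C(C)C
F5 | step 8 | methyl 2-[6-methoxy-6-[5-(triisopropylsilyl)pent-4-yn-1-yl]-1,2-dioxan-3-yl]acetate, all four stereoisomers | COC1(CCCC#C[Si](C(C)C)(C(C)C)C(C)C)CCC(CC(=O)OC)OO1
F6 | step 8 | methyl 2-[(3S*,6R*)-6-methoxy-6-[5-(triisopropylsilyl)pent-4-yn-1-yl]-1,2-dioxan-3-yl]acetate (racemate) | CO[C@@]1(CCCC#C[Si](C(C)C)(C(C)C)C(C)C)CC[C@@H](CC(=O)OC)OO1.CO[C@]1(CCCC#C[Si](C(C)C)(C(C)C)C(C)C)CC[C@H](CC(=O)OC)OO1
F7 | step 7 | 3-methoxy-8-(triisopropylsilyl)octa-1,3-dien-7-yne (mixture of double-bond isomers) | C=CC(OC)=CCCC#C[Si](C(C)C)(C(C)C)C(C)C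
F8 | step 1 | dimethyl (E)-4-bromohex-2-enedioate (racemate) | COC(=O)CC(Br)/C=C/C(=O)OC
F9 | step 6 | 1-bromo-8-(triisopropylsilyl)oct-7-yn-3-one | BrCCC(=O)CCCC#C[Si](C(C)C)(C(C)C)C(C)C
F10 | step 6 | 1-bromo-3,3-dimethoxy-8-(triisopropylsilyl)oct-7-yne | BrCCC(OC)(OC)CCCC#C[Si](C(C)C)(C(C)C)C(C)C
A1 | alternative 1 | 2-[(3S)-6-hydroperoxy-6-[5-(trimethylsilyl)pent-4-yn-1-yl]-1,2-dioxan-3-yl]acetaldehyde, both epimers at C6 | OOC1(CCCC#C[Si](C)(C)C)CC[C@@H](CC=O)OO1
A2 | alternative 1 | {5-[(4S)-4-hydroperoxycyclohex-1-en-1-yl]pent-1-yn-1-yl}trimethylsilane | OO[C@H]1CCC(CCCC#C[Si](C)(C)C)=CC1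
A3 | alternative 2 | 2-[(3S,6R)-6-methoxy-6-[5-(trimethylsilyl)pent-4-yn-1-yl]-1,2-dioxan-3-yl]ethan-1-ol | CO[C@@]1(CCCC#C[Si](C)(C)C)CC[C@@H](CCO)OO1
A4 | alternative 2 | (R)-2-[3,3-dimethoxy-8-(trimethylsilyl)oct-7-yn-1-yl]oxetane | COC(OC)(CCCC#C[Si](C)(C)C)CC[C@@H]1CCO1
A5 | alternative 3 | tert-butyl{2-[(3S,6R)-6-methoxy-6-[5-(triisopropylsilyl)pent-4-yn-1-yl]-1,2-dioxan-3-yl]ethoxy}diphenylsilane | CO[C@@]1(CCCC#C[Si](C(C)C)(C(C)C)C(C)C)CC[C@@H](CCO[Si](c2ccccc2)(c2ccccc2)C(C)(C)C)OO1
A6 | alternative 3 | tert-butyl{[(3S)-3-hydroperoxy-11-(triisopropylsilyl)undeca-6,10-diyn-1-yl]oxy}diphenylsilane | CC(C)(C)[Si](c1ccccc1)(c1ccccc1)OCC[C@@H](OO)CCC#CCCC#C[Si](C(C)C)(C(C)C)C(C)C
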